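I began from amounts and wrote the balance of the solid reagent, assuming one equivalent used per substrate converted. The cover, 1.50 in epsilon and theta, is the charge of solid reagent over the charge of substrate, c(solid reagent)/c(substrate). On that assumption a cover below one is the fractional conversion at which solid should run out, and at any cover the share of solid left is one minus conversion over cover.

common to all: substrate 0.10 M

| flask | solid reagent | remark | time |
|---|---|---|---|
| ash | 0.075 M | run made earlier |  |
| elm | 0.30 M | run made earlier |  |
| epsilon | 0.150 M |  | 25 min |
| theta | 0.150 M |  | 50 min |

| run | time / min | isomer of the product / % | substrate / % | target / % |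
|---|---|---|---|---|
| ash | 1.50 | 0 | 99.9 | 0 |
| ash | 5.00 | 0 | 96.8 | 4.5 |
| ash | 8.00 | 2.8 | 89.1 | 5.2 |
| ash | 15.0 | 5.3 | 77.1 | 17.6 |
| ash | 20.0 | 7.4 | 66.9 | 25.5 |
| ash | 25.0 | 9.4 | 58.4 | 32.4 |
| elm | 4.00 | 0.2 | 98.1 | 2.0 |
| elm | 8.00 | 1.7 | 94.1 | 7.3 |
| elm | 12.0 | 2.6 | 82.8 | 13.4 |
| elm | 15.0 | 4.8 | 75.7 | 18.3 |
| elm | 20.0 | 7.3 | 66.3 | 27.7 |
| elm | 25.0 | 8.9 | 55.5 | 36.4 |

(each reading ± 1 percentage point)

* which of these there is most of at the end, counted by the substrate in it, epsilon (target / isomer of the product / substrate)
* which of these there is most of at the end, counted by the substrate in it, theta (target / isomer of the product / substrate)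
* how much there is at the end of the one of these that leads, in percent of the substrate charged: epsilon
* how much there is at the end of the one of these that leads, in percent of the substrate charged: theta

- solid, in amounts per volume of the solution: solid reagent
- the analysis behind the earlier runs scatters by 1 percentage point, standard deviation
- at the start none of the solid reagent is in solution
- a reading or a percentage of target counts all its forms, free or not

In the ash run, solid was on paper the limiting reagent, with a cover of 0.750. Its last conversion reading, 41.6 %, stood below that. The elm run had a cover of 3.00, and at 25.0 min the runs read substrate 58.4 % and 55.5 %, with a scatter of 1 percentage point. So I expected about 57.0 % substrate in epsilon, and on my balance 71.3 % of the solid left. One number was not enough, though: the cover carries no clock, so it could not give theta's conversion.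

The forecast gave substrate at 57 % for epsilon and target at 58 % for theta, reasoning “Rate therefore doesn't depend on the amount of solid”.

Epsilon ended with substrate leading at 56.7 %, and theta with target at 63.5 %, 5.5 points above the forecast.

    substrate + partner → target, rate k1*[substrate]*[partner]^1.5 (k = 0.102 L¹·⁵ mol⁻¹·⁵ s⁻¹)
    target ⇌ isomer of the product (K = 0.420, k = 0.0167 s⁻¹)
    solid reagent ⇌ partner, rate k3*(cs3 - [partner]) while solid is left; crystals form when [partner] > cs3 (solubility = 0.0590 M, k = 0.00161 s⁻¹)
    partner + target ⇌ idle adduct, settled at all times (K = 18.5 L mol⁻¹)

In epsilon, the dissolving reached the midpoint of its turnover at 10.6 min, earlier than the path from target to isomer of the product, at 13.9 min. By 12.5 min the dissolving had 57 % of its turnover behind it. Theta's cover promised 47.4 % of the solid left, but 3.42 % of its charge stood, beside partner at 0.0392 M and idle adduct at 26.7 % of the substrate charged, counted in target too. Epsilon read at 1.0 h, with the same cover, held substrate 13.3 %; the cover promised 42.2 % of the solid, and 0 % stood.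

The numbers in the tables were computed for substances that don't exist; the scatter is artificial.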